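**Strategy.** The lactone ring (O1–C2–C3–C4–C5) is disconnected across C3–C4 and C5–O1 into dichloroketene and an enantiopure (Z)-1-alkenyl p-tolyl sulfoxide that already carries the isovanillyl CH2 group. The key step, an additive Pummerer [3,3] rearrangement with lactonisation, forms both bonds in one operation and transfers the sulfur chirality to C4. It exploits the fact that C5 is an unsubstituted O–CH2 and C3 an enolisable α-carbon: sulfur on C5 and chlorine on C3 are traceless and are removed reductively. trans-Selective α-alkylation with the vanillyl bromide and hydrogenolysis of two benzyl ethers then complete the target.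

Key step: step 4

Remark 1: the target is (3R,4R), trans; C4 (R) is set in step 4 and C3 (R) in step 7.
Remark 2: the CIP descriptor at sulfur changes from (S) in alkynyl sulfoxide 7 to (R) in alkenyl sulfoxide 8 with no change in geometry, because a 1-alkynyl carbon outranks p-tolyl and an alkenyl carbon does not.
Remark 3: aryl bromide 1 is taken as a catalogue compound; otherwise one benzylation of 5-bromo-2-methoxyphenol provides it.

**Step 1**
Reactants: 1 2-(benzyloxy)-4-bromo-1-methoxybenzene; 2 methoxyallene
Product: 4 2-(benzyloxy)-1-methoxy-4-(prop-2-yn-1-yl)benzene, via arylmagnesium bromide 3 (not isolated)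
Conditions: Mg, THF, reflux; then 2, CuBr (5 mol%), THF/Et2O, −20 °C → rt
Reagents that add atoms: methoxyallene 2, COC=C=C
Why: Copper-catalysed SN2' substitution of the allenyl ether by the aryl Grignard reagent (attack at the CH2 terminus, loss of methoxide) is a known route to 3-aryl-1-propynes; no stereocentre is formed.

**Step 2**
Reactants: 4 2-(benzyloxy)-1-methoxy-4-(prop-2-yn-1-yl)benzene; 5 (1R,2S,5R)-menthyl (S)-4-methylbenzenesulfinate
Product: 7 2-(benzyloxy)-1-methoxy-4-{3-[(S)-(4-methylphenyl)sulfinyl]prop-2-yn-1-yl}benzene, via alkynylmagnesium bromide 6 (not isolated)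
Conditions: EtMgBr, THF/toluene, 0 °C → rt; then 5, toluene, −20 °C
Reagents that add atoms: sulfinate 5, C[C@@H]1CC[C@H]([C@@H](C1)O[S@](=O)c1ccc(C)cc1)C(C)C
Why: Andersen sulfoxide synthesis, in which the alkynyl Grignard reagent displaces menthoxide at sulfur with inversion, so the sulfur stereocentre is taken from the diastereomerically pure sulfinate.

**Step 3**
Reactants: 7 2-(benzyloxy)-1-methoxy-4-{3-[(S)-(4-methylphenyl)sulfinyl]prop-2-yn-1-yl}benzene
Product: 8 2-(benzyloxy)-1-methoxy-4-{(2Z)-3-[(R)-(4-methylphenyl)sulfinyl]prop-2-en-1-yl}benzene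
Conditions: H2 (1 atm), RhCl(PPh3)3 (5 mol%), benzene, rt
Reagents that add atoms: none
Why: Homogeneous Rh(I)-catalysed syn-hydrogenation of a 1-alkynyl sulfoxide should stop at the (Z)-alkenyl sulfoxide and leaves the sulfur centre and the benzyl ether untouched.

**Step 4**
Reactants: 8 2-(benzyloxy)-1-methoxy-4-{(2Z)-3-[(R)-(4-methylphenyl)sulfinyl]prop-2-en-1-yl}benzene; 9 trichloroacetyl chloride
Product: 12 (4S,5R)-4-[3-(benzyloxy)-4-methoxybenzyl]-3,3-dichloro-5-[(4-methylphenyl)sulfanyl]dihydrofuran-2(3H)-one, via acyloxysulfonium enolate 10 (not isolated), via thionium carboxylate 11 (not isolated)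
Conditions: 9, Zn–Cu couple, Et2O, reflux
Reagents that add atoms: trichloroacetyl chloride 9, ClC(Cl)(Cl)C(Cl)=O (source of dichloroketene, ClC(Cl)=C=O)
Why: The sulfinyl oxygen of 8 adds to the carbonyl carbon of dichloroketene (made in the flask from 9 and zinc) to give zwitterion 10, whose six-atom array Cl2C=C(O−)–O–S+–CH=CH undergoes a [3,3]-sigmatropic shift that forms C3–C4 and breaks S–O, and the carboxylate of the resulting thionium ion 11 then adds to the thionium carbon to form C5–O1. This is the additive Pummerer reaction known as the Marino lactonization of 1-alkenyl aryl sulfoxides. The lactone ring is closed by 5-exo-trig attack of the carboxylate oxygen on the C=S+ carbon, after the C3–C4 bond has formed through a chair-like six-membered transition state. C4 is controlled by the sulfur stereocentre: with the (Z)-alkene the lone pair, not p-tolyl, must lie next to the cis CH2Ar group (allylic strain, p-tolyl pseudo-equatorial), so the O-bound enolate reaches only one face of the β-carbon, which for (R)-sulfur should give 4S in 12 (4R once chlorine and sulfur are gone). C5 is set cis to the benzyl group because both new bonds form on the same alkene face, and it is erased in step 5. The step needs O-acylation of the sulfoxide in preference to [2+2] cycloaddition or arene acylation, which the electron-poor sulfinyl alkene, the nucleophilic sulfinyl oxygen and the benzyl-protected phenol secure, while the O–S tether fixes the regiochemistry (carbon to the β-carbon, oxygen to the sulfur-bearing carbon).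

**Step 5**
Reactants: 12 (4S,5R)-4-[3-(benzyloxy)-4-methoxybenzyl]-3,3-dichloro-5-[(4-methylphenyl)sulfanyl]dihydrofuran-2(3H)-one
Product: 15 (R)-4-[3-(benzyloxy)-4-methoxybenzyl]dihydrofuran-2(3H)-one, via 3-chloro lactone 13 (not isolated), via 5-sulfanyl lactone 14 (not isolated)
Conditions: Bu3SnH (4.5 equiv), AIBN (cat.), toluene, reflux
Reagents that add atoms: none
Why: Radical chain reduction in which stannyl radicals abstract the two α-carbonyl chlorines and then cleave the C5–S bond via the α-acyloxyalkyl radical; C4 is not involved and keeps its configuration.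

**Step 6**
Reactants: 16 [4-(benzyloxy)-3-methoxyphenyl]methanol
Product: 17 1-(benzyloxy)-4-(bromomethyl)-2-methoxybenzene
Conditions: PBr3, Et2O, 0 °C
Reagents that add atoms: phosphorus tribromide, BrP(Br)Br
Why: Standard conversion of an electron-rich benzylic alcohol into the bromide via the phosphite ester and bromide displacement; the aryl benzyl ether should survive at 0 °C.

**Step 7**
Reactants: 15 (R)-4-[3-(benzyloxy)-4-methoxybenzyl]dihydrofuran-2(3H)-one; 17 1-(benzyloxy)-4-(bromomethyl)-2-methoxybenzene
Product: 19 (3R,4R)-3-[4-(benzyloxy)-3-methoxybenzyl]-4-[3-(benzyloxy)-4-methoxybenzyl]dihydrofuran-2(3H)-one, via lithium enolate 18 (not isolated)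
Conditions: LiHMDS, THF, −78 °C; then 17, DMPU, −78 → −30 °C
Reagents that add atoms: bromide 17, COc1cc(CBr)ccc1OCc1ccccc1
Why: Lactone enolate alkylation, in which the benzylic bromide should approach the enolate face anti to the C4 substituent, setting C3 as R (trans), which is also the thermodynamically preferred arrangement.

**Step 8**
Reactants: 19 (3R,4R)-3-[4-(benzyloxy)-3-methoxybenzyl]-4-[3-(benzyloxy)-4-methoxybenzyl]dihydrofuran-2(3H)-one
Product: 20 (3R,4R)-3-(4-hydroxy-3-methoxybenzyl)-4-(3-hydroxy-4-methoxybenzyl)dihydrofuran-2(3H)-one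
Conditions: H2 (1 atm), 10% Pd/C, EtOAc/EtOH, rt
Reagents that add atoms: none
Why: Hydrogenolysis of both aryl benzyl ethers under neutral conditions, which should leave the lactone, the methyl ethers and both stereocentres unchanged.

**Compound list**
1 | 2-(benzyloxy)-4-bromo-1-methoxybenzene | COc1ccc(Br)cc1OCc1ccccc1 | starting material
2 | methoxyallene (1-methoxypropa-1,2-diene) | COC=C=C | starting material
3 | [3-(benzyloxy)-4-methoxyphenyl]magnesium bromide | COc1ccc([Mg]Br)cc1OCc1ccccc1 | intermediate
4 | 2-(benzyloxy)-1-methoxy-4-(prop-2-yn-1-yl)benzene | COc1ccc(CC#C)cc1OCc1ccccc1 | intermediate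
5 | (1R,2S,5R)-menthyl (S)-4-methylbenzenesulfinate | C[C@@H]1CC[C@H]([C@@H](C1)O[S@](=O)c1ccc(C)cc1)C(C)C | starting material
6 | {3-[3-(benzyloxy)-4-methoxyphenyl]prop-1-yn-1-yl}magnesium bromide | COc1ccc(CC#C[Mg]Br)cc1OCc1ccccc1 | intermediate
7 | 2-(benzyloxy)-1-methoxy-4-{3-[(S)-(4-methylphenyl)sulfinyl]prop-2-yn-1-yl}benzene | COc1ccc(CC#C[S@@](=O)c2ccc(C)cc2)cc1OCc1ccccc1 | intermediate
8 | 2-(benzyloxy)-1-methoxy-4-{(2Z)-3-[(R)-(4-methylphenyl)sulfinyl]prop-2-en-1-yl}benzene | COc1ccc(C/C=C\[S@@](=O)c2ccc(C)cc2)cc1OCc1ccccc1 | intermediate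
9 | trichloroacetyl chloride | ClC(Cl)(Cl)C(Cl)=O | starting material
10 | (R)-acyloxysulfonium enolate zwitterion (O-adduct of 8 and dichloroketene, (Z)-alkene) | COc1ccc(C/C=C\[S@@+](OC([O-])=C(Cl)Cl)c2ccc(C)cc2)cc1OCc1ccccc1 | intermediate
11 | (S)-3-{[3-(benzyloxy)-4-methoxyphenyl]methyl}-2,2-dichloro-4-[(4-methylphenyl)sulfaniumylidene]butanoate (thionium carboxylate) | [O-]C(=O)C(Cl)(Cl)[C@H](C=[S+]c1ccc(C)cc1)Cc1ccc(OC)c(OCc2ccccc2)c1 | intermediate
12 | (4S,5R)-4-[3-(benzyloxy)-4-methoxybenzyl]-3,3-dichloro-5-[(4-methylphenyl)sulfanyl]dihydrofuran-2(3H)-one (4,5-cis) | O=C1O[C@H](Sc2ccc(C)cc2)[C@H](Cc2ccc(OC)c(OCc3ccccc3)c2)C1(Cl)Cl | intermediate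
13 | (4S,5R)-4-[3-(benzyloxy)-4-methoxybenzyl]-3-chloro-5-[(4-methylphenyl)sulfanyl]dihydrofuran-2(3H)-one (C3 epimers) | O=C1O[C@H](Sc2ccc(C)cc2)[C@H](Cc2ccc(OC)c(OCc3ccccc3)c2)C1Cl | intermediate
14 | (4R,5R)-4-[3-(benzyloxy)-4-methoxybenzyl]-5-[(4-methylphenyl)sulfanyl]dihydrofuran-2(3H)-one | O=C1O[C@H](Sc2ccc(C)cc2)[C@H](Cc2ccc(OC)c(OCc3ccccc3)c2)C1 | intermediate
15 | (R)-4-[3-(benzyloxy)-4-methoxybenzyl]dihydrofuran-2(3H)-one | O=C1OC[C@H](Cc2ccc(OC)c(OCc3ccccc3)c2)C1 | intermediate
16 | [4-(benzyloxy)-3-methoxyphenyl]methanol | COc1cc(CO)ccc1OCc1ccccc1 | starting material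
17 | 1-(benzyloxy)-4-(bromomethyl)-2-methoxybenzene | COc1cc(CBr)ccc1OCc1ccccc1 | intermediate
18 | lithium enolate of 15, (R)-configured at C4 | [Li]OC1=C[C@@H](Cc2ccc(OC)c(OCc3ccccc3)c2)CO1 | intermediate
19 | (3R,4R)-3-[4-(benzyloxy)-3-methoxybenzyl]-4-[3-(benzyloxy)-4-methoxybenzyl]dihydrofuran-2(3H)-one | COc1ccc(C[C@H]2COC(=O)[C@@H]2Cc2ccc(OCc3ccccc3)c(OC)c2)cc1OCc1ccccc1 | intermediate
20 | (3R,4R)-3-(4-hydroxy-3-methoxybenzyl)-4-(3-hydroxy-4-methoxybenzyl)dihydrofuran-2(3H)-one | COc1ccc(C[C@H]2COC(=O)[C@@H]2Cc2ccc(O)c(OC)c2)cc1O | target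

**Total step count:** 8. **Longest linear sequence:** 7 (steps 1, 2, 3, 4, 5, 7, 8); step 6 is a one-step side branch.

**Steps most likely to fail**

Step 4 (key step). The transfer of chirality from sulfur to C4 may be incomplete if the rearrangement leaks through the conformer with p-tolyl next to the alkene, and the thionium ion may be lost to Pummerer-type elimination before the carboxylate closes the ring. The fallback sets out from 1 and comes back at 15, with C4 set by asymmetric hydrogenation instead. Grignard reagent 3, made from 1 as in step 1, is quenched with DMF to give 3-(benzyloxy)-4-methoxybenzaldehyde F1. Stobbe condensation of F1 with dimethyl succinate (NaOMe, MeOH, reflux) should give (E)-4-[3-(benzyloxy)-4-methoxyphenyl]-3-(methoxycarbonyl)but-3-enoic acid F2. Hydrogenation with a cationic Rh(I) chiral bisphosphine catalyst (ligand antipode chosen for the R acid) should give (R)-4-[3-(benzyloxy)-4-methoxyphenyl]-3-(methoxycarbonyl)butanoic acid F3. Chemoselective reduction of the ester group of its potassium salt with Ca(BH4)2 in EtOH, followed by acid lactonisation, should return lactone 15, from which steps 7 and 8 follow unchanged.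

Step 2. The doubly activated CH2 of the alkynyl sulfoxide may isomerise to the allenyl sulfoxide under the basic magnesium species, and the acetylide may add in conjugate fashion to the product. The fallback sets out from 4 and comes back at 8; it fixes the alkene geometry before sulfur is introduced and avoids the alkynyl sulfoxide altogether. Iodination of 4 (NIS, cat. AgNO3, acetone) should give 2-(benzyloxy)-4-(3-iodoprop-2-yn-1-yl)-1-methoxybenzene F4. cis-Reduction with diimide (2-nitrobenzenesulfonohydrazide, Et3N) should give 2-(benzyloxy)-4-[(2Z)-3-iodoprop-2-en-1-yl]-1-methoxybenzene F5. Iodine–magnesium exchange with iPrMgCl·LiCl (THF, −40 °C) should give, with retention of geometry, {(1Z)-3-[3-(benzyloxy)-4-methoxyphenyl]prop-1-en-1-yl}magnesium chloride F6. Its Andersen reaction with sulfinate 5 (inversion at sulfur) should give 8 directly.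

Step 5. The chain may stall after dechlorination because homolytic cleavage of the C5–S bond is slow, leaving sulfur in the lactone. The fallback sets out from 12 and comes back at 15 and separates the two tasks mechanistically. Zinc dust in acetic acid (two-electron dechlorination) should give the 5-sulfanyl lactone 14, which is then isolated. Hydrogenolytic desulfurisation of 14 on Raney nickel deactivated in acetone (EtOH, rt) should give 15 with the aryl benzyl ether intact.

**Further compounds**
F1 | step 4 | 3-(benzyloxy)-4-methoxybenzaldehyde | COc1ccc(C=O)cc1OCc1ccccc1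
F2 | step 4 | (E)-4-[3-(benzyloxy)-4-methoxyphenyl]-3-(methoxycarbonyl)but-3-enoic acid | COC(=O)/C(=C/c1ccc(OC)c(OCc2ccccc2)c1)CC(=O)O
F3 | step 4 | (R)-4-[3-(benzyloxy)-4-methoxyphenyl]-3-(methoxycarbonyl)butanoic acid | COC(=O)[C@H](Cc1ccc(OC)c(OCc2ccccc2)c1)CC(=O)O
F4 | step 2 | 2-(benzyloxy)-4-(3-iodoprop-2-yn-1-yl)-1-methoxybenzene | COc1ccc(CC#CI)cc1OCc1ccccc1
F5 | step 2 | 2-(benzyloxy)-4-[(2Z)-3-iodoprop-2-en-1-yl]-1-methoxybenzene | COc1ccc(C/C=C\I)cc1OCc1ccccc1
F6 | step 2 | {(1Z)-3-[3-(benzyloxy)-4-methoxyphenyl]prop-1-en-1-yl}magnesium chloride | COc1ccc(C/C=C\[Mg]Cl)cc1OCc1ccccc1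
F0 | step 5 | none | none
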